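A direct plan would start from 1-(3,4-dimethoxyphenyl)propan-1-one A1 and convert it into its trimethylsilyl enol ether A2; oxidation of A2 with PhI(OAc)2/BF3·OEt2 would give an enolonium species, which unprotected eugenol A3 would have to attack through its free ortho carbon to give the racemic α-aryl ketone A4.
Noyori hydrogenation of A4 under dynamic kinetic resolution would then have to set both stereocentres in the last step.
Such a plan would be short, three steps from A1 with none wasted; its weakness would be that it rests on two unproven events.
The oxidative α-arylation that joins A2 and A3 would be the weakest step: a trivalent iodine oxidant would meet the free, electron-rich phenol A3, which such reagents dearomatise or couple at oxygen, and the carbon nucleophiles known for enolonium species are indoles and pyrroles, not phenols.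
The reduction would be the second: C-2 would first be made racemic and then left to an epimerisation by excess KOtBu that must outrun reduction of a hindered, phenoxide-bearing ketone, so both stereocentres would be left to chance until the end.
It would also be the step least welcome on late material: strong base may move the allyl double bond into conjugation, and the product, a benzylic alcohol beside a phenol, closes to a dihydrobenzofuran with traces of acid.

**Plan of the new route**
The retrosynthesis cuts C-4–allyl of ring A (the phenol ring) first, then C-1–O together with C-2–H, then C-1–ring B (the dimethoxyphenyl ring) and C-2–CH3; the ring A–C-2 bond is never made, because C-2 is the CHO carbon of o-vanillin.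
Ring A therefore comes first and is homologated to an alkyne; ring B joins last, at C-1, by methylalumination/cross-coupling, which gives the flat (E)-1,2-diarylpropene.
Feature that makes the key step possible: C-1 (H, OH, ring B) and C-2 (H, CH3, ring A) are adjacent CH carbons whose OH and H lie on the same face when rings A and B are anti. That is the syn H–OH adduct of the (E)-alkene with oxygen on the CH carbon, so one asymmetric hydroboration sets both centres.
Second feature: the allyl group is para to a phenol OH whose two ortho carbons are occupied (OMe and the side chain), the product pattern of a Claisen–Cope shift of the O-allyl ether; the allyl group thus enters last, from oxygen, and no protecting group is isolated.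
Hence no oxidant meets a free phenol in a C–C bond formation, no ketone or epimerisable C-2 occurs, both stereocentres arise together and stereospecifically on an early intermediate, and no strong base acts while the allyl group is present.

Key step: step 3

Remark: the facial preference of isopinocampheylborane for the diarylpropene is assumed to follow that known for 1-arylcycloalkenes; this fixes only which enantiomer of α-pinene the reagent is made from.

Step 1
Reactants: 1 2-hydroxy-3-methoxybenzaldehyde (o-vanillin)
Product: 2 2-ethynyl-6-methoxyphenol
Conditions: dimethyl (1-diazo-2-oxopropyl)phosphonate (1.5 equiv), K2CO3 (3 equiv), MeOH, 0 → 23 °C; aq NH4Cl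
Reagents that add atoms: dimethyl (1-diazo-2-oxopropyl)phosphonate, CC(=O)C(=[N+]=[N-])P(=O)(OC)OC
Why: Seyferth–Gilbert homologation in its Ohira–Bestmann form: the diazomethylphosphonate anion released by methanolysis adds to the aldehyde, dimethyl phosphate is lost and the resulting alkylidene carbene rearranges by 1,2-hydrogen shift with loss of N2, so the CHO carbon (the future C-2) becomes the inner alkyne carbon under carbonate conditions that only deprotonate the phenol; no stereocentre is formed.

Step 2
Reactants: 2 2-ethynyl-6-methoxyphenol; 3 4-iodo-1,2-dimethoxybenzene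
Product: 5 (E)-2-[1-(3,4-dimethoxyphenyl)prop-1-en-2-yl]-6-methoxyphenol, via alkenylalane 4 (not isolated)
Conditions: Me3Al (3.5 equiv), Cp2ZrCl2 (0.25 equiv), ClCH2CH2Cl, 0 → 23 °C; then 3 (1.0 equiv), Pd(PPh3)4 (5 mol %), ZnCl2 (0.3 equiv), THF, 23 °C; aq potassium sodium tartrate; Et3N-deactivated SiO2
Reagents that add atoms: trimethylaluminium, C[Al](C)C
Why: Zirconium-catalysed methylalumination of the terminal alkyne followed by palladium-catalysed cross-coupling of the alkenylalane (Negishi): methyl and aluminium add syn with methyl on the aryl-bearing carbon (the future C-2), the C–Al bond is replaced by ring B with retention, so rings A and B end up trans in (E)-5, and the first equivalent of Me3Al merely turns the phenol into its aluminium phenoxide.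

Step 3
Reactants: 5 (E)-2-[1-(3,4-dimethoxyphenyl)prop-1-en-2-yl]-6-methoxyphenol
Product: 8 2-[(1S,2S)-1-(3,4-dimethoxyphenyl)-1-hydroxypropan-2-yl]-6-methoxyphenol, via trimethylsilyl ether 6 (not isolated), via isopinocampheylborane adduct 7 (not isolated)
Conditions: (Me3Si)2NH (0.7 equiv), saccharin (1 mol %), THF, 60 °C, then evaporate; (1S,2R,3S,5S)-isopinocampheylborane [from (−)-α-pinene, pre-formed THF solution] (1.3 equiv), THF, −25 → 0 °C; 3 M NaOH, 30% H2O2, 0 → 23 °C; pH 7 phosphate buffer; Et3N-deactivated SiO2
Reagents that add atoms: hydrogen peroxide, OO (the oxygen on C-1); hexamethyldisilazane, C[Si](C)(C)N[Si](C)(C)C (supplies the silyl group of intermediate 6 only); (1S,2R,3S,5S)-isopinocampheylborane, C[C@@H]1[C@@H](B)C[C@H]2C[C@@H]1C2(C)C (supplies boron and the isopinocampheyl group of intermediate 7 only; of it only the hydrogen on C-2 remains in 8)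
Why: Asymmetric hydroboration–oxidation with monoisopinocampheylborane: after the phenol is masked in situ as its trimethylsilyl ether 6, so that no aryloxyborane can deliver hydride intramolecularly, B–H adds through the four-centre transition state syn across C-1=C-2 with boron on the less hindered CH carbon C-1 and hydrogen on the fully substituted C-2 (7), and alkaline hydrogen peroxide then replaces boron by OH with retention and cleaves the silyl ether. The closest known reaction type is the hydroboration of 1-phenylcyclopentene and of 2-aryl-2-butenes with the same reagent; no ring is closed. The relative configuration of both new stereocentres follows from syn addition to the (E)-alkene: with rings A and B anti, OH on C-1 and H on C-2 lie on the same face, which is the 1S,2S/1R,2R pair. The absolute configuration is controlled by the isopinocampheyl group: the reagent from (+)-α-pinene is known to give (1S,2R)-trans-2-phenylcyclopentanol, which corresponds to attack on the 1R,2R face of 6, so the reagent from (−)-α-pinene is used for 1S,2S. The step needs regioselectivity (secondary against tertiary carbon, reinforced by the bulk of the reagent), facial selectivity (reagent control) and chemoselectivity, the last being secured because 5 holds no other C=C bond, the allyl group not yet being present.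

Step 4
Reactants: 8 2-[(1S,2S)-1-(3,4-dimethoxyphenyl)-1-hydroxypropan-2-yl]-6-methoxyphenol; 9 allyl bromide (3-bromoprop-1-ene)
Product: 10 (1S,2S)-2-(2-allyloxy-3-methoxyphenyl)-1-(3,4-dimethoxyphenyl)propan-1-ol
Conditions: K2CO3 (2 equiv), acetone, 56 °C
Reagents that add atoms: none
Why: Williamson ether synthesis: carbonate deprotonates only the phenol, so the secondary benzylic alcohol and both stereocentres are untouched, and the O-allyl ether formed is the substrate of the para-Claisen shift.

Step 5
Reactants: 10 (1S,2S)-2-(2-allyloxy-3-methoxyphenyl)-1-(3,4-dimethoxyphenyl)propan-1-ol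
Product: 13 4-allyl-2-[(1S,2S)-1-(3,4-dimethoxyphenyl)-1-hydroxypropan-2-yl]-6-methoxyphenol, via ortho-dienone 11 (not isolated), via para-dienone 12 (not isolated)
Conditions: PhNEt2, 190 °C, sealed tube, Ar; solvent removed by bulb-to-bulb distillation; Et3N-deactivated SiO2
Reagents that add atoms: none
Why: para-Claisen rearrangement: the aromatic Claisen [3,3] shift to a substituted ortho carbon gives a cyclohexa-2,4-dienone (11, or its isomer at the other ortho carbon) that cannot enolise, a Cope [3,3] shift moves the allyl group on to C-4 (12) and enolisation restores the phenol; because both ortho carbons of ring A carry substituents only the para position can end the sequence, the amine solvent keeps the medium free of acid, and neither stereocentre takes part.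

**Compound list**
1 | 2-hydroxy-3-methoxybenzaldehyde (o-vanillin) | COc1cccc(C=O)c1O | starting material
2 | 2-ethynyl-6-methoxyphenol | COc1cccc(C#C)c1O | intermediate
3 | 4-iodo-1,2-dimethoxybenzene | COc1ccc(I)cc1OC | starting material
4 | dimethyl[(E)-2-(2-dimethylalumanyloxy-3-methoxyphenyl)prop-1-enyl]alumane | COc1cccc(/C(C)=C/[Al](C)C)c1O[Al](C)C | intermediate
5 | (E)-2-[1-(3,4-dimethoxyphenyl)prop-1-en-2-yl]-6-methoxyphenol | COc1cccc(/C(C)=C/c2ccc(OC)c(OC)c2)c1O | intermediate
6 | [2-[(E)-1-(3,4-dimethoxyphenyl)prop-1-en-2-yl]-6-methoxyphenoxy]trimethylsilane | COc1cccc(/C(C)=C/c2ccc(OC)c(OC)c2)c1O[Si](C)(C)C | intermediate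
7 | [(1S,2R)-1-(3,4-dimethoxyphenyl)-2-(3-methoxy-2-trimethylsilyloxyphenyl)propyl][(1S,2R,3S,5S)-2,6,6-trimethylbicyclo[3.1.1]heptan-3-yl]borane | C[C@@H]1[C@@H](B[C@H](c2ccc(OC)c(OC)c2)[C@@H](C)c2cccc(OC)c2O[Si](C)(C)C)C[C@H]2C[C@@H]1C2(C)C | intermediate
8 | 2-[(1S,2S)-1-(3,4-dimethoxyphenyl)-1-hydroxypropan-2-yl]-6-methoxyphenol | COc1cccc([C@H](C)[C@H](O)c2ccc(OC)c(OC)c2)c1O | intermediate
9 | allyl bromide (3-bromoprop-1-ene) | C=CCBr | starting material
10 | (1S,2S)-2-(2-allyloxy-3-methoxyphenyl)-1-(3,4-dimethoxyphenyl)propan-1-ol | C=CCOc1c(OC)cccc1[C@H](C)[C@H](O)c1ccc(OC)c(OC)c1 | intermediate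
11 | 6-allyl-2-[(1S,2S)-1-(3,4-dimethoxyphenyl)-1-hydroxypropan-2-yl]-6-methoxycyclohexa-2,4-dien-1-one (either configuration at C-6) | C=CCC1(OC)C=CC=C([C@H](C)[C@H](O)c2ccc(OC)c(OC)c2)C1=O | intermediate
12 | 4-allyl-2-[(1S,2S)-1-(3,4-dimethoxyphenyl)-1-hydroxypropan-2-yl]-6-methoxycyclohexa-2,5-dien-1-one (either configuration at C-4) | C=CCC1C=C(OC)C(=O)C([C@H](C)[C@H](O)c2ccc(OC)c(OC)c2)=C1 | intermediate
13 | 4-allyl-2-[(1S,2S)-1-(3,4-dimethoxyphenyl)-1-hydroxypropan-2-yl]-6-methoxyphenol | C=CCc1cc(OC)c(O)c([C@H](C)[C@H](O)c2ccc(OC)c(OC)c2)c1 | target

**Count and risks**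
Total step count: 5. Longest linear sequence: 5 steps (1 → 2 → 5 → 8 → 10 → 13).

The three steps most likely to fail:

Step 3 (key step). The chiral borane may discriminate the two faces of an acyclic, doubly conjugated alkene incompletely, may add slowly to the hindered double bond, or may deliver part of the boron to C-2. The fallback sets out from 5 and gives up reagent control in favour of resolution. 5 would be silylated as in step 3, hydroborated with BH3·SMe2 (THF, 0 → 23 °C) and oxidised (NaOH, H2O2); syn addition still fixes the relative configuration, so 8 should form together with its mirror image (1R,2R)-2-[1-(3,4-dimethoxyphenyl)-1-hydroxypropan-2-yl]-6-methoxyphenol F1. The two enantiomers would be separated by preparative chromatography on an amylose carbamate chiral stationary phase, and the route is rejoined at 8.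

Step 2. The ortho aluminium phenoxide may chelate the alkenyl aluminium and erode the (E) geometry, or add to the alkyne and close a benzofuran, and methyl may transfer to palladium in place of the alkenyl group. The fallback sets out from 3 and builds the alkene from the ring B side. Sonogashira coupling of 3 with propyne (PdCl2(PPh3)2, CuI, Et3N, THF) should give 1,2-dimethoxy-4-(prop-1-yn-1-yl)benzene F2. Copper-catalysed syn protoboration (CuCl, NaOtBu, 4,5-bis(diphenylphosphino)-9,9-dimethylxanthene, B2pin2, MeOH, THF) should place boron on the methyl-bearing carbon and give 2-[(Z)-1-(3,4-dimethoxyphenyl)prop-1-en-2-yl]-4,4,5,5-tetramethyl-1,3,2-dioxaborolane F3. Suzuki–Miyaura coupling of F3 with commercial 2-bromo-6-methoxyphenol (Pd(OAc)2, 2-dicyclohexylphosphino-2′,6′-dimethoxybiphenyl, K3PO4, toluene/H2O, 80 °C) with retention comes back to the route at 5.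

Step 5. At the rearrangement temperature the benzylic carbinol may lose water and close onto the newly freed phenol, or the allyl group may stall at the dienone stage. The fallback sets out from 8 and replaces the sigmatropic shift by halogenation and cross-coupling. Bromination of 8 (NBS, MeCN, −20 °C), directed by the free phenol to its only open para position, should give 4-bromo-2-[(1S,2S)-1-(3,4-dimethoxyphenyl)-1-hydroxypropan-2-yl]-6-methoxyphenol F4. Suzuki–Miyaura allylation of F4 (allylboronic acid pinacol ester, Pd(PPh3)4, CsF, THF, 65 °C) comes back to the route at 13.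

**Further compounds**
F1 | step 3 | (1R,2R)-2-[1-(3,4-dimethoxyphenyl)-1-hydroxypropan-2-yl]-6-methoxyphenol | COc1cccc([C@@H](C)[C@@H](O)c2ccc(OC)c(OC)c2)c1O
F2 | step 2 | 1,2-dimethoxy-4-(prop-1-yn-1-yl)benzene | CC#Cc1ccc(OC)c(OC)c1
F3 | step 2 | 2-[(Z)-1-(3,4-dimethoxyphenyl)prop-1-en-2-yl]-4,4,5,5-tetramethyl-1,3,2-dioxaborolane | C/C(B1OC(C)(C)C(C)(C)O1)=C\c1ccc(OC)c(OC)c1
F4 | step 5 | 4-bromo-2-[(1S,2S)-1-(3,4-dimethoxyphenyl)-1-hydroxypropan-2-yl]-6-methoxyphenol | COc1cc(Br)cc([C@H](C)[C@H](O)c2ccc(OC)c(OC)c2)c1O
A1 | direct plan | 1-(3,4-dimethoxyphenyl)propan-1-one | CCC(=O)c1ccc(OC)c(OC)c1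
A2 | direct plan | (Z)-[1-(3,4-dimethoxyphenyl)prop-1-enyloxy]trimethylsilane | C/C=C(\O[Si](C)(C)C)c1ccc(OC)c(OC)c1
A3 | direct plan | eugenol (4-allyl-2-methoxyphenol) | C=CCc1ccc(O)c(OC)c1
A4 | direct plan | 2-(5-allyl-2-hydroxy-3-methoxyphenyl)-1-(3,4-dimethoxyphenyl)propan-1-one (racemic) | C=CCc1cc(OC)c(O)c(C(C)C(=O)c2ccc(OC)c(OC)c2)c1
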